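**Retrosynthetic overview**
- Numbering runs along the chain from C1 (lactone C=O) to C12 (CH3). Ring A is the δ-lactone (C1–C5 and the oxygen on C5). Ring B is the tetrahydrofuran (C4–C7 and the oxygen on C4, called O4).
- Enabling feature: the ring-B oxygen on C7 and the benzoate oxygen on C10 stand 1,4 across the E-C8=C9 alkene, and this ring oxygen is O4 of ring A, three carbons from C7. The array O–C7–C8=C9–C10–O is therefore the retron of a 1,4-oxidation of a 4,6-dienol.
- Disconnection 1 (last step): C7–O4 and C10–OBz are cut together. This leaves a monocyclic (7E,9E)-dienyl triol lactone, benzoic acid and an oxidant. Ring B, C7, C10 and the alkene geometry all arise in one operation.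
- Disconnection 2: C6–C7 is made by Nozaki–Hiyama–Kishi coupling of a ring-A C6 aldehyde (C3, C4, C5 from D-galactal) with an (E,E)-iododiene (C11 from (R)-but-3-en-2-ol, C8 and C9 from crotonaldehyde, C7 from CHI3).
- Ring order: ring A is present from the start as the pyran ring of D-galactal and reaches the lactone level in step 2. Ring B is closed last.

Key step: step 9

Remark: in this numbering the target is 3R,4R,5R,6R,7S,10S,11R, and all four substituents on ring B are cis. D-galactal, (R)-but-3-en-2-ol, crotonaldehyde and benzoic acid are taken as commercial.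

**Step 1**
Reactants: 1 D-galactal
Product: 2 3,4,6-tri-O-triethylsilyl-D-galactal
Conditions: TESCl (3.6 equiv), imidazole, DMF, 0 °C to rt
Reagents that add atoms: chlorotriethylsilane, CC[Si](Cl)(CC)CC
Why: Imidazole-promoted silyl ether formation on all three hydroxyls is routine for glycals and touches no stereocentre; TES is chosen because the primary ether can later be oxidised selectively and the secondary ones fall to buffered fluoride.

**Step 2**
Reactants: 2 3,4,6-tri-O-triethylsilyl-D-galactal
Product: 3 2-deoxy-3,4,6-tri-O-triethylsilyl-D-lyxo-hexono-1,5-lactone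
Conditions: pyridinium chlorochromate [C5H5NH][CrO3Cl] (3 equiv), NaOAc, 4 Å MS, CH2Cl2, rt
Reagents that add atoms: pyridinium chlorochromate, [O-][Cr](=O)(=O)Cl.c1cc[nH+]cc1
Why: Chlorochromate oxidation of a cyclic enol ether to the lactone, a reaction type known for ether-protected glycals, puts oxygen on C1 and shifts hydrogen to C2, so ring A reaches its final oxidation level with C3–C5 untouched.

**Step 3**
Reactants: 3 2-deoxy-3,4,6-tri-O-triethylsilyl-D-lyxo-hexono-1,5-lactone
Product: 5 2-deoxy-3,4-di-O-triethylsilyl-D-lyxo-hexodialdono-1,5-lactone (C6 aldehyde), via alkoxysulfonium chloride 4 (not isolated)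
Conditions: (COCl)2, DMSO, CH2Cl2, −78 to −40 °C; then Et3N, −78 to −20 °C
Reagents that add atoms: none
Why: Swern conditions cleave and oxidise a primary TES ether in one operation while secondary TES ethers survive (selective Swern oxidation of primary silyl ethers), and the low temperature should keep the α-acyloxy aldehyde from epimerising at C5 or eliminating O4.

**Step 4**
Reactants: 6 (R)-but-3-en-2-ol
Product: 7 (R)-but-3-en-2-yl acetate
Conditions: Ac2O, Et3N, DMAP (cat.), CH2Cl2, 0 °C to rt
Reagents that add atoms: acetic anhydride, CC(=O)OC(C)=O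
Why: DMAP-catalysed acetylation acylates at oxygen, so the C11 configuration is retained and the final C11 ester is in place from the outset.

**Step 5**
Reactants: 7 (R)-but-3-en-2-yl acetate; 8 (E)-crotonaldehyde (5 equiv)
Product: 9 (4R,2E)-4-acetoxypent-2-enal
Conditions: second-generation Hoveyda–Grubbs catalyst RuCl2(SIMes)(=CH-C6H4-2-OiPr) (3 mol %), CH2Cl2, 40 °C
Reagents that add atoms: none
Why: Olefin cross metathesis of a terminal allylic acetate with excess crotonaldehyde should give the conjugated E-enal under thermodynamic control and does not touch C11.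

**Step 6**
Reactants: 9 (4R,2E)-4-acetoxypent-2-enal
Product: 10 (2R,3E,5E)-6-iodohexa-3,5-dien-2-yl acetate
Conditions: CHI3 (2 equiv), CrCl2 (6 equiv), THF, 0 °C
Reagents that add atoms: iodoform, IC(I)I
Why: In the Takai olefination the geminal dichromium reagent from CHI3 adds to the aldehyde and eliminates to the E-alkenyl iodide, a course well established for enals, which completes the E,E-iododiene.

**Step 7**
Reactants: 5 2-deoxy-3,4-di-O-triethylsilyl-D-lyxo-hexodialdono-1,5-lactone; 10 (2R,3E,5E)-6-iodohexa-3,5-dien-2-yl acetate
Product: 12 3,4-di-O-TES δ-lactone carrying at C5 the (1R,2E,4E,6R)-6-acetoxy-1-hydroxyhepta-2,4-dienyl chain (6R carbinol), via dienylchromium dichloride 11 (not isolated)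
Conditions: CrCl2 (5 equiv), NiCl2 (1 mol %), DMSO, rt; then H2O
Reagents that add atoms: none
Why: In the Nozaki–Hiyama–Kishi coupling the alkenylchromium reagent forms with retention of geometry and adds only to the aldehyde (lactone, acetate and silyl ethers are inert), and the new C6 centre (R, 5,6-anti) should follow the polar Felkin–Anh model with the poorly chelating acyloxy C5–O bond perpendicular to the carbonyl.

**Step 8**
Reactants: 12 6R dienyl carbinol bis-TES ether
Product: 13 (4R,5R,6R)-6-[(1R,2E,4E,6R)-6-acetoxy-1-hydroxyhepta-2,4-dien-1-yl]-4,5-dihydroxytetrahydro-2H-pyran-2-one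
Conditions: HF·pyridine, pyridine, THF, 0 °C; quench with Me3SiOMe, evaporate
Reagents that add atoms: none
Why: Pyridine-buffered fluoride cleavage of secondary TES ethers is mild enough for the dienyl carbinol, the allylic acetate and the β-hydroxy lactone, and the non-aqueous quench avoids hydrolytic opening of ring A and its reclosure on O4.

**Step 9**
Reactants: 13 dienyl triol lactone; 14 benzoic acid (5 equiv)
Product: 16 CNP0230210.1, via π-allylpalladium chloride complex 15 (not isolated)
Conditions: Pd(OAc)2 (10 mol %), LiCl (20 mol %), PhCO2Li (2 equiv), p-benzoquinone (2 equiv), dry acetone, 20 °C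
Reagents that add atoms: none
Why: Divalent palladium binds the s-trans (7E,9E)-diene, the axial C4 hydroxyl of ring A adds to C7 anti to the metal to give π-allyl complex 15, chloride on palladium then leaves only external attack of benzoate at C10, again anti to the metal, and benzoquinone returns the released zerovalent palladium to the divalent state. The closest known reaction type is the palladium/benzoquinone-catalysed intramolecular 1,4-oxyacyloxylation of conjugated dienes, known for cyclic dienols and for acyclic 4,6-dienols, in which catalytic LiCl switches the carboxylate from internal to external delivery. Ring B closes in the 5-exo-trig mode, and its cis fusion to ring A is enforced by the gauche relation of the axial O4 and the equatorial C6 on the lactone. C7 (S) is controlled by the allylic C6 hydroxyl, which takes the in-plane position next to the reacting alkene (the cis-directing effect of an allylic oxygen known from iodo-, mercurio- and palladium-induced 5-exo closures of 4-pentene-1,3-diols) and so puts C8 cis to O6, whereas C10 (S) is relayed from C7 because two anti attacks on the same face of an E,E-diene fix the 7,10-relationship and leave the syn,syn-allyl unit as the E-C8=C9 alkene. The step needs chemoselectivity among three free hydroxyls and 1,4- over 1,2-regioselectivity: only O4 reaches C7 through a five-membered transition state (O3 would need a bridged ring on a diaxial lactone, O6 a three-membered one), and benzoate should prefer C10, the allyl terminus remote from the new ring oxygen and from the bicyclic bulk. Because the benzoate enters as a nucleophile at carbon, the C3 and C6 hydroxyls and the C11 acetate need neither protection nor later differentiation.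

**Compound list**
1 | D-galactal | OC[C@H]1OC=C[C@@H](O)[C@H]1O | starting material
2 | 3,4,6-tri-O-triethylsilyl-D-galactal | CC[Si](CC)(CC)OC[C@H]1OC=C[C@@H](O[Si](CC)(CC)CC)[C@H]1O[Si](CC)(CC)CC | intermediate
3 | 2-deoxy-3,4,6-tri-O-triethylsilyl-D-lyxo-hexono-1,5-lactone | CC[Si](CC)(CC)OC[C@H]1OC(=O)C[C@@H](O[Si](CC)(CC)CC)[C@H]1O[Si](CC)(CC)CC | intermediate
4 | C6 alkoxy(dimethyl)sulfonium chloride of the 3,4-di-O-TES lactone | C[S+](C)OC[C@H]1OC(=O)C[C@@H](O[Si](CC)(CC)CC)[C@H]1O[Si](CC)(CC)CC.[Cl-] | intermediate
5 | 2-deoxy-3,4-di-O-triethylsilyl-D-lyxo-hexodialdono-1,5-lactone | O=C[C@H]1OC(=O)C[C@@H](O[Si](CC)(CC)CC)[C@H]1O[Si](CC)(CC)CC | intermediate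
6 | (R)-but-3-en-2-ol | O[C@H](C)C=C | starting material
7 | (R)-but-3-en-2-yl acetate | CC(=O)O[C@H](C)C=C | intermediate
8 | (E)-crotonaldehyde | C/C=C/C=O | starting material
9 | (4R,2E)-4-acetoxypent-2-enal | CC(=O)O[C@H](C)/C=C/C=O | intermediate
10 | (2R,3E,5E)-6-iodohexa-3,5-dien-2-yl acetate | CC(=O)O[C@H](C)/C=C/C=C/I | intermediate
11 | (1E,3E,5R)-5-acetoxyhexa-1,3-dienylchromium dichloride | CC(=O)O[C@H](C)/C=C/C=C/[Cr](Cl)Cl | intermediate
12 | 6R dienyl carbinol, 3,4-di-O-TES δ-lactone | CC(=O)O[C@H](C)/C=C/C=C/[C@@H](O)[C@H]1OC(=O)C[C@@H](O[Si](CC)(CC)CC)[C@H]1O[Si](CC)(CC)CC | intermediate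
13 | (4R,5R,6R)-6-[(1R,2E,4E,6R)-6-acetoxy-1-hydroxyhepta-2,4-dien-1-yl]-4,5-dihydroxytetrahydro-2H-pyran-2-one | CC(=O)O[C@H](C)/C=C/C=C/[C@@H](O)[C@H]1OC(=O)C[C@@H](O)[C@H]1O | intermediate
14 | benzoic acid | O=C(O)c1ccccc1 | starting material
15 | chloro(η3-C8–C10-allyl)palladium complex of the cyclised bicycle, metal anti to O4 (drawn as its ion set) | CC(=O)O[C@H](C)/C=C/[CH-][C@@H]1O[C@H]2[C@H](OC(=O)C[C@H]2O)[C@@H]1O.[Pd+2].[Cl-] | intermediate
16 | CNP0230210.1, (3R,4R,5R,6R,7S,8E,10S,11R) in chain numbering | CC(=O)O[C@H](C)[C@H](/C=C/[C@@H]1O[C@H]2[C@H](OC(=O)C[C@H]2O)[C@@H]1O)OC(=O)c1ccccc1 | target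

**Totals**
- Total step count: 9.
- Longest linear sequence: 6 steps (steps 1, 2, 3, 7, 8, 9 from D-galactal). The side-chain branch (steps 4, 5, 6, then 7, 8, 9) is equally long.

**Steps most likely to fail**

**Step 9 (key step)**
- What may go wrong: closure on the other diene face, so that C8 ends trans to O6; benzoate attack at C8 instead of C10; internal instead of external benzoate delivery; syn/anti isomerisation of the allyl unit; or migration of the lactone from O5 to the freed O4 before palladium acts.
- Fallback: ring closure is separated from side-chain oxygenation, C7 is put under ligand control, and C10 and C11 are brought in preset. It sets out from 5 and 7 and comes back at 16.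
- Aldehyde 5 is coupled under Nozaki–Hiyama–Kishi conditions (CrCl2, catalytic NiCl2) with (E)-3-iodoallyl acetate F1 to give the 6R allylic acetate carbinol F2. HF·pyridine then frees the triol allylic acetate F3.
- A Tsuji–Trost etherification (Pd2(dba)3·CHCl3, the matched enantiomer of the DACH-phenyl Trost ligand, CH2Cl2) closes ring B by O4 attack at C7 and gives the 2-vinyl bicyclic diol lactone F4.
- In parallel, 7 is ozonised (O3, then Me2S) to (R)-2-acetoxypropanal F5. This is vinylated with vinyl bromide, CrCl2 and catalytic NiCl2 (Felkin–Anh, 10,11-anti) to the allylic alcohol F6, which is benzoylated (BzCl, pyridine) to (3S,4R)-4-acetoxypent-1-en-3-yl benzoate F7.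
- E-selective cross metathesis of F4 with F7 (second-generation Hoveyda–Grubbs catalyst) gives 16 without protecting groups.

**Step 7**
- What may go wrong: a weak Felkin–Anh bias at C6, or epimerisation at C5 and β-elimination of O4 in aldehyde 5 on the Lewis-acidic chromium salts.
- Fallback: C6 is set by reagent-controlled reduction instead of during C–C bond formation. It sets out from 12 as obtained (mixed at C6) and comes back at 12.
- Dess–Martin oxidation (NaHCO3, CH2Cl2) gives the dienone F8. Corey–Bakshi–Shibata reduction ((R)-Me-CBS, catecholborane, toluene, −78 °C, with the dienyl arm acting as the large group) should then return the 6R alcohol 12.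

**Step 2**
- What may go wrong: loss of the acid-labile primary silyl ether on the acidic chromium reagent followed by over-oxidation, or allylic transposition with loss of O3.
- Fallback: the operation is split into hydration and a neutral lactol oxidation. It sets out from 2 and comes back at 3.
- Ph3P·HBr (catalytic) with H2O in THF adds water to the enol ether and gives the 2-deoxy lactol F9 as an anomeric mixture. Fétizon oxidation (Ag2CO3 on Celite, toluene, reflux) converts it into 3.

**Further compounds**
F1 | step 9 | (E)-3-iodoallyl acetate | CC(=O)OC/C=C/I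
F2 | step 9 | 6R allylic acetate carbinol, 3,4-di-O-TES δ-lactone | CC(=O)OC/C=C/[C@@H](O)[C@H]1OC(=O)C[C@@H](O[Si](CC)(CC)CC)[C@H]1O[Si](CC)(CC)CC
F3 | step 9 | triol allylic acetate | CC(=O)OC/C=C/[C@@H](O)[C@H]1OC(=O)C[C@@H](O)[C@H]1O
F4 | step 9 | 2-vinyl bicyclic diol lactone (7S, all-cis ring B) | C=C[C@@H]1O[C@H]2[C@H](OC(=O)C[C@H]2O)[C@@H]1O
F5 | step 9 | (R)-2-acetoxypropanal | CC(=O)O[C@H](C)C=O
F6 | step 9 | (2R,3S)-3-hydroxypent-4-en-2-yl acetate | CC(=O)O[C@H](C)[C@H](C=C)O
F7 | step 9 | (3S,4R)-4-acetoxypent-1-en-3-yl benzoate | CC(=O)O[C@H](C)[C@H](C=C)OC(=O)c1ccccc1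
F8 | step 7 | C6 dienone, 3,4-di-O-TES δ-lactone | CC(=O)O[C@H](C)/C=C/C=C/C(=O)[C@H]1OC(=O)C[C@@H](O[Si](CC)(CC)CC)[C@H]1O[Si](CC)(CC)CC
F9 | step 2 | 2-deoxy-3,4,6-tri-O-triethylsilyl-D-lyxo-hexopyranose (anomeric mixture) | CC[Si](CC)(CC)OC[C@H]1OC(O)C[C@@H](O[Si](CC)(CC)CC)[C@H]1O[Si](CC)(CC)CC
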